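Read the charges and the runs first, since you want a quick number for the new flask.

the same everywhere: free catalyst 1.5 mM; impurity 0.41 mM

|  | starting material | reagent | precatalyst | remark | time |
|---|---|---|---|---|---|
| spring | 0.50 M | 2 M | 1 mM | run made earlier |  |
| autumn | 0.75 M | 2 M | 1 mM | run made earlier |  |
| flask | 1.0 M | 2.00 M | 1.0 mM |  | 2.0 min |

| run | time / min | starting material / % | product / % | open intermediate / % |
|---|---|---|---|---|
| spring | 0.200 | 82.6 | 0.5 | 19.7 |
| spring | 0.333 | 75.8 | 0.6 | 24.7 |
| spring | 0.500 | 72.4 | 0.5 | 30.3 |
| spring | 0.833 | 65.9 | 0.6 | 31.8 |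
| spring | 1.33 | 64.1 | 3.2 | 33.0 |
| spring | 2.50 | 60.1 | 9.8 | 31.8 |
| autumn | 0.417 | 72.7 | 0 | 27.1 |
| autumn | 0.833 | 67.6 | 1.8 | 33.2 |
| autumn | 1.33 | 63.6 | 3.5 | 34.9 |
| autumn | 1.50 | 64.4 | 5.2 | 32.6 |
| autumn | 2.00 | 60.5 | 7.2 | 32.3 |
| autumn | 2.50 | 59.1 | 8.6 | 30.0 |

(scatter of a reading: 1 percentage point)

- share of the starting material used up at 2.0 min
- product at 2.0 min, in percent of the starting material charged
- open intermediate at 2.0 min, in percent of the starting material charged
- amount of product if the flask were left three thousand times as long, in percent of the starting material charged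

- the analysis behind the earlier runs scatters by 1 percentage point, standard deviation

1. Pool the spring and autumn runs. At 2.50 min, spring reads 9.8% product and autumn 8.6%, a gap of 1.2 percentage points with a scatter of 1 point on each reading. Percentages that stay close while the charge goes from 0.50 M to 0.75 M read as pseudo-first-order behaviour in starting material, so I carry them to the new flask.

2. Between 0.833 min and 2.50 min, the pooled product climbs from 1.20% to 9.20%. That reads as 0.0480 min⁻¹, the product rate: the share of the charge turned into product per minute on the straight stretch.

3. A constant rate integrates to a line: product equals the product rate times the time after a lag. Running the line back to zero product gives a lag of 0.583 min.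

4. For the new flask at 2.0 min, this line gives 6.80% product.

5. My forecast says 38.5% used up, 7% product, 31.5% open intermediate and 97% product in the long run; it carries the runs over to the new flask on the ground that “The chemistry therefore behaves as roughly first order in substrate”. Its product figure sits slightly above the line's.

The new flask gives 39.0% used up, 6.73% product, 32.2% open intermediate and 100% product in the long run.

    free catalyst + impurity → spent catalyst (k = 38700 M⁻¹ s⁻¹)
    reagent + catalyst intermediate → second catalyst + product (k = 4.58 M⁻¹ s⁻¹)
    starting material + free catalyst ⇌ free catalyst + open intermediate (K = 0.550, k = 19.5 M⁻¹ s⁻¹)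
    precatalyst → second catalyst (k = 0.0241 s⁻¹)
    second catalyst + open intermediate ⇌ catalyst intermediate (K = 0.355 M⁻¹, k = 32.0 M⁻¹ s⁻¹)

The new flask's 6.73% at 2.0 min stands beside 6.80% from the product rate, a gap of 0.070 points. Now read the same flask at 5.0 min: the product rate gives 21.2%, and that flask holds 20.1%. Between the two times its product rose by 0.0446 min⁻¹, against the 0.0480 min⁻¹ read from the runs, while starting material went from 61.0% to 52.3% and open intermediate from 32.2% to 27.6%.

The runs are calculated with made-up constants; scatter was added.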